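The dihydropyran ring is cut across C4–C3 and O1–C2 (chroman numbering), which uncovers an ortho-quinone methide (O1=C8a–C4a=C4H2) on ring A and 2-methylprop-1-enyl pinacolboronate. A chiral phosphoric acid releases the quinone methide from a salicyl alcohol and steers an inverse-demand oxa-[4+2] cycloaddition that closes the pyran and sets C3 as a C–B bond, later oxidised with retention to the carbinol. The step exploits the gem-dimethyl carbon C2, whose tertiary cation character forces O1 onto C2 and the methylene onto the boron-bearing carbon; an allyl ether on O5 leaves O1 as the only oxygen able to cyclise. Chalcone assembly and deallylation follow.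

Key step: step 3

Assumption: the sense of induction of the chiral phosphoric acid in step 3 cannot be predicted with certainty; the route is written for the enantiomer that delivers (S)-8, to be chosen from the two equally available acids once a first run shows the sense.

Step 1
Reactants: 1 1-(2,4-dihydroxy-6-methoxyphenyl)ethan-1-one
Product: 2 1-[2-hydroxy-6-methoxy-4-(prop-2-en-1-yloxy)phenyl]ethan-1-one
Conditions: allyl bromide (1.05 equiv), K2CO3, acetone, reflux
Reagents that add atoms: allyl bromide, C=CCBr
Why: Williamson etherification, in which the 4-hydroxyl, not hydrogen-bonded to the acetyl carbonyl, is the more acidic and nucleophilic oxygen and should be alkylated selectively, blocking the oxygen that must not enter the pyran ring.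

Step 2
Reactants: 2 1-[2-hydroxy-6-methoxy-4-(prop-2-en-1-yloxy)phenyl]ethan-1-one; 3 formaldehyde (used as paraformaldehyde)
Product: 5 1-[2-hydroxy-3-(hydroxymethyl)-6-methoxy-4-(prop-2-en-1-yloxy)phenyl]ethan-1-one, via benzodioxaborin 4 (not isolated)
Conditions: PhB(OH)2 (1.2 equiv), EtCO2H (cat.), toluene, reflux, Dean–Stark; then propane-1,3-diol, THF, rt; purification on base-washed silica
Reagents that add atoms: none
Why: Nagata ortho-hydroxymethylation, in which the aryl phenylboronate formed at the free phenol delivers formaldehyde through a six-membered transition state to the only open ortho position (between the hydroxyl and the allyloxy group), and diol exchange then liberates the salicyl alcohol.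

Step 3
Reactants: 5 1-[2-hydroxy-3-(hydroxymethyl)-6-methoxy-4-(prop-2-en-1-yloxy)phenyl]ethan-1-one; 6 4,4,5,5-tetramethyl-2-(2-methylprop-1-en-1-yl)-1,3,2-dioxaborolane
Product: 8 1-[(3S)-7-methoxy-2,2-dimethyl-5-(prop-2-en-1-yloxy)-3-(4,4,5,5-tetramethyl-1,3,2-dioxaborolan-2-yl)-3,4-dihydro-2H-chromen-8-yl]ethan-1-one, via ortho-quinone methide 7 (not isolated)
Conditions: TRIP [3,3'-bis(2,4,6-triisopropylphenyl)-1,1'-binaphthyl-2,2'-diyl hydrogen phosphate] (10 mol%, its enantiomer chosen for the (S)-boronate 8), 6 (3 equiv), 5 Å MS, toluene, 25 °C, slow addition of 5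
Reagents that add atoms: none
Why: Proposed new method: the phosphoric acid ionises the benzylic alcohol of 5 to the ortho-quinone methide 7, held to the chiral phosphate by a hydrogen bond at O1, and the boron-bearing carbon of 6 attacks the exocyclic methylene C4 while the developing tertiary cation at the gem-dimethyl carbon, further stabilised by hyperconjugation with the C–B bond, is captured by O1 in an asynchronous inverse-electron-demand oxa-[4+2] cycloaddition. The closest known reaction types are the chiral-phosphoric-acid-catalysed hetero-Diels–Alder reaction of ortho-quinone methides from ortho-hydroxybenzyl alcohols with styrenes and the thermal cycloaddition of ortho-quinone methides with trisubstituted alkenes, neither of which has been shown for a boryl-substituted dienophile. The dihydropyran ring is closed by this [4+2] cycloaddition (a 6-endo capture of the cation by O1 if the process is stepwise). The single new stereocentre C3 should be set by catalyst control, the chiral phosphate pocket selecting one enantiotopic face of the alkene, and is wanted as (S); boron stands in for the hydroxyl group. The step needs regioselectivity (methylene to C3, O1 to C2), secured by the cation-stabilising gem-dimethyl terminus and the non-donating boryl group, and site selectivity between O1 and O5, secured by the allyl ether on O5. Excess 6 and slow addition of 5 should suppress Friedel–Crafts self-condensation of 7 at its free ring position.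

Step 4
Reactants: 8 1-[(3S)-7-methoxy-2,2-dimethyl-5-(prop-2-en-1-yloxy)-3-(4,4,5,5-tetramethyl-1,3,2-dioxaborolan-2-yl)-3,4-dihydro-2H-chromen-8-yl]ethan-1-one
Product: 9 1-[(3S)-3-hydroxy-7-methoxy-2,2-dimethyl-5-(prop-2-en-1-yloxy)-3,4-dihydro-2H-chromen-8-yl]ethan-1-one
Conditions: NaBO3·4H2O, THF/H2O (1:1), rt
Reagents that add atoms: sodium perborate tetrahydrate, [Na+].[Na+].O[B-]1(O)OO[B-](O)(O)OO1
Why: Oxidation of an alkylboronate, in which the peroxoborate adds to boron and C3 migrates from boron to oxygen with retention, so the (S)-C–B bond should become the (S)-carbinol while the aryl ketone and the allyl ether stay inert.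

Step 5
Reactants: 9 1-[(3S)-3-hydroxy-7-methoxy-2,2-dimethyl-5-(prop-2-en-1-yloxy)-3,4-dihydro-2H-chromen-8-yl]ethan-1-one; 10 4-(prop-2-en-1-yloxy)benzaldehyde
Product: 11 (2E)-1-[(3S)-3-hydroxy-7-methoxy-2,2-dimethyl-5-(prop-2-en-1-yloxy)-3,4-dihydro-2H-chromen-8-yl]-3-[4-(prop-2-en-1-yloxy)phenyl]prop-2-en-1-one
Conditions: KOH (aq., 50%), EtOH, rt
Reagents that add atoms: none
Why: Claisen–Schmidt condensation, in which the methyl ketone is the only enolisable site, both ortho-oxygens are alkylated so no flavanone can form, and dehydration of the aldol should give the conjugated (E)-enone under thermodynamic control without touching C3.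

Step 6
Reactants: 11 (2E)-1-[(3S)-3-hydroxy-7-methoxy-2,2-dimethyl-5-(prop-2-en-1-yloxy)-3,4-dihydro-2H-chromen-8-yl]-3-[4-(prop-2-en-1-yloxy)phenyl]prop-2-en-1-one
Product: 12 (2E)-1-[(3S)-3,5-dihydroxy-7-methoxy-2,2-dimethyl-3,4-dihydro-2H-chromen-8-yl]-3-(4-hydroxyphenyl)prop-2-en-1-one
Conditions: Pd(PPh3)4 (5 mol%), K2CO3, MeOH/THF, rt
Reagents that add atoms: none
Why: Tsuji–Trost deallylation, in which zerovalent palladium ionises each aryl allyl ether to a π-allyl complex and a phenoxide and methanol traps the allyl fragment, leaving the enone, the carbinol, the methyl ether and the C3 stereocentre untouched.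

Compound list
1 | 1-(2,4-dihydroxy-6-methoxyphenyl)ethan-1-one | CC(=O)c1c(O)cc(O)cc1OC | starting material
2 | 1-[2-hydroxy-6-methoxy-4-(prop-2-en-1-yloxy)phenyl]ethan-1-one | CC(=O)c1c(O)cc(OCC=C)cc1OC | intermediate
3 | formaldehyde (used as paraformaldehyde) | C=O | starting material
4 | 1-[7-methoxy-2-phenyl-5-(prop-2-en-1-yloxy)-4H-1,3,2-benzodioxaborinin-8-yl]ethan-1-one | CC(=O)c1c(OC)cc(OCC=C)c2c1OB(c1ccccc1)OC2 | intermediate (not isolated)
5 | 1-[2-hydroxy-3-(hydroxymethyl)-6-methoxy-4-(prop-2-en-1-yloxy)phenyl]ethan-1-one | CC(=O)c1c(O)c(CO)c(OCC=C)cc1OC | intermediate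
6 | 4,4,5,5-tetramethyl-2-(2-methylprop-1-en-1-yl)-1,3,2-dioxaborolane | CC(C)=CB1OC(C)(C)C(C)(C)O1 | starting material
7 | 2-acetyl-3-methoxy-6-methylidene-5-(prop-2-en-1-yloxy)cyclohexa-2,4-dien-1-one | CC(=O)C1=C(OC)C=C(OCC=C)C(=C)C1=O | intermediate (not isolated)
8 | 1-[(3S)-7-methoxy-2,2-dimethyl-5-(prop-2-en-1-yloxy)-3-(4,4,5,5-tetramethyl-1,3,2-dioxaborolan-2-yl)-3,4-dihydro-2H-chromen-8-yl]ethan-1-one | CC(=O)c1c(OC)cc(OCC=C)c2c1OC(C)(C)[C@@H](B1OC(C)(C)C(C)(C)O1)C2 | intermediate
9 | 1-[(3S)-3-hydroxy-7-methoxy-2,2-dimethyl-5-(prop-2-en-1-yloxy)-3,4-dihydro-2H-chromen-8-yl]ethan-1-one | CC(=O)c1c(OC)cc(OCC=C)c2c1OC(C)(C)[C@@H](O)C2 | intermediate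
10 | 4-(prop-2-en-1-yloxy)benzaldehyde | O=Cc1ccc(OCC=C)cc1 | starting material
11 | (2E)-1-[(3S)-3-hydroxy-7-methoxy-2,2-dimethyl-5-(prop-2-en-1-yloxy)-3,4-dihydro-2H-chromen-8-yl]-3-[4-(prop-2-en-1-yloxy)phenyl]prop-2-en-1-one | COc1cc(OCC=C)c2c(c1C(=O)/C=C/c1ccc(OCC=C)cc1)OC(C)(C)[C@@H](O)C2 | intermediate
12 | (2E)-1-[(3S)-3,5-dihydroxy-7-methoxy-2,2-dimethyl-3,4-dihydro-2H-chromen-8-yl]-3-(4-hydroxyphenyl)prop-2-en-1-one | COc1cc(O)c2c(c1C(=O)/C=C/c1ccc(O)cc1)OC(C)(C)[C@@H](O)C2 | target

Total step count: 6. Longest linear sequence: 6 steps (1 → 2 → 5 → 8 → 9 → 11 → 12).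

Steps most likely to fail

Step 3 (the step that bears the label). The chiral phosphate may discriminate poorly between the two faces of the alkenyl boronate. The β-boryl cation may lose boron before O1 closes the ring, giving alkenylation instead of annulation. The quinone methide may also oligomerise by Friedel–Crafts attack on a second arene. The fallback uses known chemistry, sets out from 5 and comes back at 9. Compound 5 is warmed with 2-methylprop-1-enylboronic acid (toluene, 4 Å MS, 60 °C), so that the quinone methide is alkenylated by conjugate addition of the boronate with loss of boron. This should give the ortho-prenylphenol 1-[2-hydroxy-6-methoxy-3-(3-methylbut-2-en-1-yl)-4-(prop-2-en-1-yloxy)phenyl]ethan-1-one F1. Shi epoxidation of the trisubstituted alkene follows, with the enantiomer of the D-fructose-derived ketone (made from L-fructose), Oxone (2KHSO5·KHSO4·K2SO4), K2CO3 buffer and MeCN/dimethoxymethane/H2O at 0 °C. The L-fructose-derived ketone is chosen because the D-fructose-derived ketone is expected to give the (R)-epoxide; the monosubstituted allyl ether alkene should react far more slowly. This should give the epoxide 1-[3-{[(2S)-3,3-dimethyloxiran-2-yl]methyl}-2-hydroxy-6-methoxy-4-(prop-2-en-1-yloxy)phenyl]ethan-1-one F2. Camphorsulfonic acid (cat., CH2Cl2, 0 °C) should then open the epoxide at its tertiary carbon by 6-endo attack of O1, with the configuration at the carbinol carbon retained, to give 9. In this fallback the ring closure forms only the O1–C2 bond.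

Step 2. The chelated phenol may form the aryl boronate slowly, and the electron-rich salicyl alcohol may ionise during purification. The fallback sets out from 2 and comes back at 5. Magnesium-mediated ortho-formylation (MgCl2, Et3N, paraformaldehyde, MeCN, reflux), which is specific for the position ortho to the free phenol, should give 3-acetyl-2-hydroxy-4-methoxy-6-(prop-2-en-1-yloxy)benzaldehyde F3. Reduction of the aldehyde in the presence of the hindered, hydrogen-bonded ketone (NaBH4, MeOH/THF, −20 °C) should then give 5.

Step 5. The di-ortho-substituted methyl ketone may enolise slowly, and the reversible aldol may not drain to the enone. The fallback sets out from 9 and comes back at 11. The alkoxide–enolate dianion of 9 (LiN(SiMe3)2, 2.2 equiv, THF, −78 °C) is treated with 10 in an irreversible directed aldol addition. This should give 1-[(3S)-3-hydroxy-7-methoxy-2,2-dimethyl-5-(prop-2-en-1-yloxy)-3,4-dihydro-2H-chromen-8-yl]-3-hydroxy-3-[4-(prop-2-en-1-yloxy)phenyl]propan-1-one F4 as a mixture of epimers at the new carbinol. Acid-catalysed dehydration of the activated benzylic carbinol (TsOH·H2O cat., toluene, 50 °C) should then give 11.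

Further compounds
F1 | step 3 | 1-[2-hydroxy-6-methoxy-3-(3-methylbut-2-en-1-yl)-4-(prop-2-en-1-yloxy)phenyl]ethan-1-one | CC(=O)c1c(O)c(CC=C(C)C)c(OCC=C)cc1OC
F2 | step 3 | 1-[3-{[(2S)-3,3-dimethyloxiran-2-yl]methyl}-2-hydroxy-6-methoxy-4-(prop-2-en-1-yloxy)phenyl]ethan-1-one | CC(=O)c1c(O)c(C[C@@H]2OC2(C)C)c(OCC=C)cc1OC
F3 | step 2 | 3-acetyl-2-hydroxy-4-methoxy-6-(prop-2-en-1-yloxy)benzaldehyde | CC(=O)c1c(O)c(C=O)c(OCC=C)cc1OC
F4 | step 5 | 1-[(3S)-3-hydroxy-7-methoxy-2,2-dimethyl-5-(prop-2-en-1-yloxy)-3,4-dihydro-2H-chromen-8-yl]-3-hydroxy-3-[4-(prop-2-en-1-yloxy)phenyl]propan-1-one | COc1cc(OCC=C)c2c(c1C(=O)CC(O)c1ccc(OCC=C)cc1)OC(C)(C)[C@@H](O)C2
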